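**Retrosynthetic overview**

1. The target is reached from the fully protected all-cis pyranol (ring A as bis-benzyl ether, ring B as pivalate) by pivalate methanolysis and debenzylation.
2. Key disconnection is pyran O1–C2. The strategy rests on C2 being the benzylic carbon of ring A, whose oxygen at ring position 4 is para to C2. C2 can therefore be carried as a plain CH2 and oxidised at the anode, and the C6 oxygen then closes the pyran, the only ring formed, as the last skeletal event.
3. The open-chain precursor is the anti-(3S,5S)-1,7-diarylheptane-3,5-diol, made by Ru/(S)-BINAP hydrogenation of the 3,5-dione, so both carbinol centres come from one catalyst.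
4. The dione comes from C-acylation of the methyl-side lithium enolate of pivaloylated 4-(4-hydroxyphenyl)butan-2-one (C4–C7, ring B) with the N-acylbenzotriazole of the 3-arylpropanoic acid (C1–C3, ring A).
5. That acid comes from benzylated 3,4-dihydroxy-5-methoxybenzaldehyde and Meldrum's acid by a one-pot reductive Knoevenagel sequence.

Key step: step 7

Assumption: open-chain intermediates are numbered as heptanes from the ring-A end (heptane C1, C3, C5 become pyran C2, C4, C6), and the 3,5-dione is drawn as the diketone although its chelated enol should predominate.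

**Route**

Step 1
Reactants: 1 3,4-dihydroxy-5-methoxybenzaldehyde
Product: 2 3,4-bis(benzyloxy)-5-methoxybenzaldehyde
Conditions: BnBr (2.3 equiv), K2CO3 (3 equiv), DMF, 60 °C
Reagents that add atoms: benzyl bromide, BrCc1ccccc1
Why: Williamson etherification of both phenoxides; the benzyl ethers keep ring A electron-rich for the anodic step and should survive everything up to the final hydrogenolysis.

Step 2
Reactants: 2 3,4-bis(benzyloxy)-5-methoxybenzaldehyde; 3 Meldrum's acid (2,2-dimethyl-1,3-dioxane-4,6-dione)
Product: 6 3-[3,4-bis(benzyloxy)-5-methoxyphenyl]propanoic acid, via arylidene Meldrum's acid 4 (not isolated), via arylmethyl Meldrum's acid 5 (not isolated)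
Conditions: HCO2H/Et3N (5:2), rt, then 95 °C
Reagents that add atoms: none
Why: One-pot reductive Knoevenagel sequence: condensation gives the strongly electrophilic arylidene Meldrum's acid, formate transfers hydride to its β-carbon, and the hot medium opens the dioxanedione and decarboxylates it to the saturated acid; no hydrogenation metal is present, so the benzyl ethers should stay intact.

Step 3
Reactants: 6 3-[3,4-bis(benzyloxy)-5-methoxyphenyl]propanoic acid
Product: 7 1-{3-[3,4-bis(benzyloxy)-5-methoxyphenyl]propanoyl}-1H-benzotriazole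
Conditions: 1H-benzotriazole (4 equiv), SOCl2 (1 equiv), CH2Cl2, rt
Reagents that add atoms: 1H-benzotriazole, c1ccc2[nH]nnc2c1
Why: Carboxyl activation by the sulfinyl-bis(benzotriazole) formed in the flask gives a neutral, isolable acyl donor whose leaving group has no acidic proton, as the enolate acylation requires.

Step 4
Reactants: 8 4-(4-hydroxyphenyl)butan-2-one
Product: 9 4-(3-oxobutyl)phenyl pivalate
Conditions: PivCl (1.1 equiv), Et3N, DMAP (cat.), CH2Cl2, 0 °C to rt
Reagents that add atoms: pivaloyl chloride, CC(C)(C)C(Cl)=O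
Why: Phenol O-acylation; the hindered ester should resist enolates at low temperature and makes ring B too electron-poor to be oxidised in step 7.

Step 5
Reactants: 9 4-(3-oxobutyl)phenyl pivalate; 7 1-{3-[3,4-bis(benzyloxy)-5-methoxyphenyl]propanoyl}-1H-benzotriazole
Product: 11 1-[3,4-bis(benzyloxy)-5-methoxyphenyl]-7-[4-(pivaloyloxy)phenyl]heptane-3,5-dione, via lithium enolate 10 (not isolated)
Conditions: LDA (2.1 equiv), 9 (2.1 equiv), THF, −78 °C; then 7 (1 equiv), −78 to −20 °C; aq. NH4Cl
Reagents that add atoms: none
Why: Crossed Claisen-type C-acylation: LDA at −78 °C removes a methyl proton under kinetic control, the enolate attacks the N-acylbenzotriazole at carbon, and the second equivalent of enolate absorbs the acidic proton of the new 1,3-diketone; the surplus ketone is recovered.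

Step 6
Reactants: 11 1-[3,4-bis(benzyloxy)-5-methoxyphenyl]-7-[4-(pivaloyloxy)phenyl]heptane-3,5-dione
Product: 13 (3S,5S)-1-[3,4-bis(benzyloxy)-5-methoxyphenyl]-7-[4-(pivaloyloxy)phenyl]heptane-3,5-diol (anti), via β-hydroxy ketone 12 (not isolated)
Conditions: H2 (60 bar), RuCl2[(S)-BINAP] (1 mol %), EtOH/CH2Cl2, 50 °C
Reagents that add atoms: none
Why: Noyori asymmetric hydrogenation of a 1,3-diketone: each carbonyl is reduced through a ruthenium chelate with the neighbouring oxygen and the (S)-BINAP complex should give the S carbinol both times, so the catalyst-controlled second reduction leads to the anti diol and most of the enantiomeric error of the first reduction should end up in the separable syn diol; the homogeneous catalyst should not cleave benzyl ethers.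

Step 7
Reactants: 13 (3S,5S)-1-[3,4-bis(benzyloxy)-5-methoxyphenyl]-7-[4-(pivaloyloxy)phenyl]heptane-3,5-diol
Product: 15 (2S,4R,6S)-2-[3,4-bis(benzyloxy)-5-methoxyphenyl]-6-{2-[4-(pivaloyloxy)phenyl]ethyl}tetrahydro-2H-pyran-4-ol (all-cis), via benzylic cation 14 (not isolated)
Conditions: graphite anode, Pt cathode, undivided cell, constant current (about 2.1 F/mol), Et4NBF4 (0.1 M), MeCN/HFIP (4:1), 2,6-lutidine (3 equiv), rt
Reagents that add atoms: none
Why: Proposed new method: ring A, a 1,2,3-trialkoxy-5-alkylbenzene expected to be several hundred millivolts easier to oxidise than the acyloxy-substituted ring B, gives up one electron at the anode, 2,6-lutidine removes the ring-bound benzylic proton at heptane C1, and the benzylic radical is oxidised at once to the alkoxy-stabilised, quinone-methide-like cation 14 while protons are reduced to H2 at the cathode. The closest known reaction types are anodic benzylic C–H alkoxylation of alkoxy-substituted alkylbenzenes and quinone-mediated oxidative cyclisation of 1,3-diarylpropanes to flavans; what is new is capture of such a cation by an aliphatic hydroxyl of a free 1,3-diol to close a tetrahydropyran. The pyran closes by 6-exo-trig attack of the C5 hydroxyl on the cationic carbon, and the C3 hydroxyl cannot compete because it could only form an oxetane. The new centre (pyran C2) is set by a chair transition state with the aryl group, the C4 hydroxyl and the C6 side chain all equatorial, which is also the thermodynamic isomer reached if the benzylic ether re-ionises. The step needs ring A to be oxidised selectively and only once: the pivalate takes ring B out of the accessible potential window, the radical cation should lose the ring-bound benzylic proton in preference to an OCH2Ph or OCH3 proton because only the former overlaps directly with the ring π-system, and the charge is held near two electrons per molecule because the product is itself a benzylic ether that further current would consume.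

Step 8
Reactants: 15 (2S,4R,6S)-2-[3,4-bis(benzyloxy)-5-methoxyphenyl]-6-{2-[4-(pivaloyloxy)phenyl]ethyl}tetrahydro-2H-pyran-4-ol
Product: 16 (2S,4R,6S)-2-[3,4-bis(benzyloxy)-5-methoxyphenyl]-6-[2-(4-hydroxyphenyl)ethyl]tetrahydro-2H-pyran-4-ol
Conditions: K2CO3 (1.5 equiv), MeOH/THF, rt
Reagents that add atoms: none
Why: Base-mediated methanolysis (transesterification) of the aryl pivalate; it is done before debenzylation so that the air-sensitive catechol is never exposed to base.

Step 9
Reactants: 16 (2S,4R,6S)-2-[3,4-bis(benzyloxy)-5-methoxyphenyl]-6-[2-(4-hydroxyphenyl)ethyl]tetrahydro-2H-pyran-4-ol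
Product: 17 (2S,4R,6S)-2-(3,4-dihydroxy-5-methoxyphenyl)-6-[2-(4-hydroxyphenyl)ethyl]tetrahydro-2H-pyran-4-ol
Conditions: H2 (1 atm), 10% Pd/C, EtOAc, rt
Reagents that add atoms: none
Why: Hydrogenolysis of the two aryl benzyl ethers, which should be cleaved much faster than the cyclic benzylic C2–O1 bond in a neutral solvent; the reaction is stopped once both benzyl groups are gone and no stereocentre is touched.

**Compound list**

1 | 3,4-dihydroxy-5-methoxybenzaldehyde | COc1cc(C=O)cc(O)c1O | starting material
2 | 3,4-bis(benzyloxy)-5-methoxybenzaldehyde | COc1cc(C=O)cc(OCc2ccccc2)c1OCc1ccccc1 | intermediate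
3 | Meldrum's acid (2,2-dimethyl-1,3-dioxane-4,6-dione) | CC1(C)OC(=O)CC(=O)O1 | starting material
4 | 5-[3,4-bis(benzyloxy)-5-methoxybenzylidene]-2,2-dimethyl-1,3-dioxane-4,6-dione | COc1cc(C=C2C(=O)OC(C)(C)OC2=O)cc(OCc2ccccc2)c1OCc1ccccc1 | intermediate
5 | 5-[3,4-bis(benzyloxy)-5-methoxybenzyl]-2,2-dimethyl-1,3-dioxane-4,6-dione | COc1cc(CC2C(=O)OC(C)(C)OC2=O)cc(OCc2ccccc2)c1OCc1ccccc1 | intermediate
6 | 3-[3,4-bis(benzyloxy)-5-methoxyphenyl]propanoic acid | COc1cc(CCC(=O)O)cc(OCc2ccccc2)c1OCc1ccccc1 | intermediate
7 | 1-{3-[3,4-bis(benzyloxy)-5-methoxyphenyl]propanoyl}-1H-benzotriazole | COc1cc(CCC(=O)n2nnc3ccccc32)cc(OCc2ccccc2)c1OCc1ccccc1 | intermediate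
8 | 4-(4-hydroxyphenyl)butan-2-one | CC(=O)CCc1ccc(O)cc1 | starting material
9 | 4-(3-oxobutyl)phenyl pivalate | CC(=O)CCc1ccc(OC(=O)C(C)(C)C)cc1 | intermediate
10 | lithium 4-[4-(pivaloyloxy)phenyl]but-1-en-2-olate | [Li+].C=C([O-])CCc1ccc(OC(=O)C(C)(C)C)cc1 | intermediate
11 | 1-[3,4-bis(benzyloxy)-5-methoxyphenyl]-7-[4-(pivaloyloxy)phenyl]heptane-3,5-dione | COc1cc(CCC(=O)CC(=O)CCc2ccc(OC(=O)C(C)(C)C)cc2)cc(OCc2ccccc2)c1OCc1ccccc1 | intermediate
12 | (5S)-7-[3,4-bis(benzyloxy)-5-methoxyphenyl]-5-hydroxy-1-[4-(pivaloyloxy)phenyl]heptan-3-one (one of the two mono-reduced regioisomers, which behave alike) | COc1cc(CC[C@H](O)CC(=O)CCc2ccc(OC(=O)C(C)(C)C)cc2)cc(OCc2ccccc2)c1OCc1ccccc1 | intermediate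
13 | (3S,5S)-1-[3,4-bis(benzyloxy)-5-methoxyphenyl]-7-[4-(pivaloyloxy)phenyl]heptane-3,5-diol | COc1cc(CC[C@H](O)C[C@H](CCc2ccc(OC(=O)C(C)(C)C)cc2)O)cc(OCc2ccccc2)c1OCc1ccccc1 | intermediate
14 | (3S,5S)-1-[3,4-bis(benzyloxy)-5-methoxyphenyl]-3,5-dihydroxy-7-[4-(pivaloyloxy)phenyl]heptan-1-ylium (benzylic cation) | COc1cc([CH+]C[C@H](O)C[C@H](CCc2ccc(OC(=O)C(C)(C)C)cc2)O)cc(OCc2ccccc2)c1OCc1ccccc1 | intermediate
15 | (2S,4R,6S)-2-[3,4-bis(benzyloxy)-5-methoxyphenyl]-6-{2-[4-(pivaloyloxy)phenyl]ethyl}tetrahydro-2H-pyran-4-ol | COc1cc([C@@H]2C[C@H](O)C[C@H](CCc3ccc(OC(=O)C(C)(C)C)cc3)O2)cc(OCc2ccccc2)c1OCc1ccccc1 | intermediate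
16 | (2S,4R,6S)-2-[3,4-bis(benzyloxy)-5-methoxyphenyl]-6-[2-(4-hydroxyphenyl)ethyl]tetrahydro-2H-pyran-4-ol | COc1cc([C@@H]2C[C@H](O)C[C@H](CCc3ccc(O)cc3)O2)cc(OCc2ccccc2)c1OCc1ccccc1 | intermediate
17 | (2S,4R,6S)-2-(3,4-dihydroxy-5-methoxyphenyl)-6-[2-(4-hydroxyphenyl)ethyl]tetrahydro-2H-pyran-4-ol | COc1cc([C@@H]2C[C@H](O)C[C@H](CCc3ccc(O)cc3)O2)cc(O)c1O | target

**Step count**

Total steps: 9. Longest linear sequence: 8 (steps 1, 2, 3, 5, 6, 7, 8, 9).

**Steps most likely to fail**

Step 7 (the new anodic cyclisation). The charge may pass on into the product, whose benzylic ether C–H can be oxidised in turn and open the ring to a ketone. The radical cation may lose a benzyl-ether proton instead of the ring-bound benzylic one. The cation may eliminate to a styrene before the hydroxyl closes, helped by the fact that the para benzyloxy group is flanked by two ortho oxygens and may not conjugate fully. The fallback uses known chemistry, sets out from aldehyde 2 and comes back at phenol 16. Commercial 4-(3-hydroxypropyl)phenol is pivaloylated on the phenoxide oxygen (PivCl, aq. NaOH, CH2Cl2, Bu4NHSO4) to 4-(3-hydroxypropyl)phenyl pivalate F1. This is oxidised with Dess–Martin periodinane to 3-[4-(pivaloyloxy)phenyl]propanal F2. Brown allylation with (+)-B-allyldiisopinocampheylborane (Et2O, −78 °C, ethanolamine work-up) should give (S)-1-[4-(pivaloyloxy)phenyl]hex-5-en-3-ol F3. Prins cyclisation of F3 with 2 (TFA, CH2Cl2, 0 °C, kept cold to limit oxonia-Cope exchange) should close the pyran through a chair oxocarbenium–alkene transition state with all substituents equatorial, giving the all-cis 4-trifluoroacetate F4. K2CO3 in MeOH then removes the trifluoroacetate and the pivalate together to give 16.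

Step 5 (enolate acylation). Enolisation may occur partly on the methylene side, acylation may go to oxygen, or proton exchange between the acidic product and the enolate may stall conversion. The fallback sets out from acid 6 and comes back at diketone 11, so the stereochemistry still comes from step 6. BH3·SMe2 reduces 6 to 3-[3,4-bis(benzyloxy)-5-methoxyphenyl]propan-1-ol F5. Dess–Martin oxidation gives 3-[3,4-bis(benzyloxy)-5-methoxyphenyl]propanal F6. Aldol addition of the LDA-derived enolate of ketone 9 (THF, −78 °C) gives the racemic β-hydroxy ketone F7, and a second Dess–Martin oxidation converts F7 into 11.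

Step 9 (hydrogenolysis). The benzylic C2–O1 bond of the pyran may be cleaved alongside the benzyl ethers, opening the ring to a 1,7-diarylheptanediol. The fallback sets out from 16 and comes back at target 17 without new intermediates: Lewis-acid debenzylation with BCl3 and pentamethylbenzene as benzyl-cation scavenger in CH2Cl2 at −78 °C, followed by a methanol quench, replaces the reductive cleavage.

**Further compounds**

F1 | step 7 | 4-(3-hydroxypropyl)phenyl pivalate | CC(C)(C)C(=O)Oc1ccc(CCCO)cc1
F2 | step 7 | 3-[4-(pivaloyloxy)phenyl]propanal | CC(C)(C)C(=O)Oc1ccc(CCC=O)cc1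
F3 | step 7 | (S)-1-[4-(pivaloyloxy)phenyl]hex-5-en-3-ol | C=CC[C@H](CCc1ccc(OC(=O)C(C)(C)C)cc1)O
F4 | step 7 | (2S,4R,6S)-2-[3,4-bis(benzyloxy)-5-methoxyphenyl]-6-{2-[4-(pivaloyloxy)phenyl]ethyl}tetrahydro-2H-pyran-4-yl trifluoroacetate | COc1cc([C@@H]2C[C@H](OC(=O)C(F)(F)F)C[C@H](CCc3ccc(OC(=O)C(C)(C)C)cc3)O2)cc(OCc2ccccc2)c1OCc1ccccc1
F5 | step 5 | 3-[3,4-bis(benzyloxy)-5-methoxyphenyl]propan-1-ol | COc1cc(CCCO)cc(OCc2ccccc2)c1OCc1ccccc1
F6 | step 5 | 3-[3,4-bis(benzyloxy)-5-methoxyphenyl]propanal | COc1cc(CCC=O)cc(OCc2ccccc2)c1OCc1ccccc1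
F7 | step 5 | rac-7-[3,4-bis(benzyloxy)-5-methoxyphenyl]-5-hydroxy-1-[4-(pivaloyloxy)phenyl]heptan-3-one | COc1cc(CCC(O)CC(=O)CCc2ccc(OC(=O)C(C)(C)C)cc2)cc(OCc2ccccc2)c1OCc1ccccc1
F0 | step 9 | none | none
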